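The ten-membered carbocycle is closed last at C4–C5 by an intramolecular Nozaki–Hiyama–Kishi reaction of the alkenyl triflate/aldehyde 15. This step also creates the C4=CH2/C5–OH unit.
C7–C8 is made by an indium Barbier union of furanone aldehyde 7 (C1–C4, C8–C10, C14, C15) with bromide 11 (C5–C7, C11–C13, from (R)-glyceraldehyde acetonide and methyl acrylate). Acid then exchanges the acetonide for the γ-lactone.
The furanone ring O–C10–C1–C2–C3 is not closed as a five-membered ring. The furan of 2-acetyl-5-methylfuran (its carbons are C1–C4) is oxidised to the six-membered pyranone O–C10–C1–C2–C3–C4. That ring contracts by moving the ring oxygen from C4 to C3 and expels C4 as the acetyl group that later becomes C4=CH2.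
Enabling feature: C1(=O)–C2=C3–C4 is a 1,4-dioxygenated but-2-ene, that is, an oxidised 2,5-disubstituted furan. The C10 oxygen sits next to C1 and can reach both C4 (six-ring hemiketal) and C3 (five-ring vinylogous ester). A bromine on C3 supplies the missing oxidation level and the leaving group.
Ring order: furan → pyranone → furanone (step 3), γ-lactone (step 10), ten-membered ring (step 12).

Key step: step 3

Numbering: germacrane locants of the target are used throughout. These are C1 ketone, C2=C3 furanone alkene, C4(=C15H2), C5 carbinol, C6 lactone O–CH, C7, C8 ester-bearing CH, C9 CH2, C10 quaternary carbon with methyl C14, C11=C13H2 and C12 lactone C=O. The target is 5R,6S,7R,8R,10R.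
The ligand enantiomer in step 2 is chosen to deliver allyl to the Re face of ketone 2.

Step 1
Reactants: 1 1-(5-methylfuran-2-yl)ethan-1-one
Product: 2 1-(4-bromo-5-methylfuran-2-yl)ethan-1-one
Conditions: Br2 (1.05 equiv), AlCl3 (2.5 equiv), CH2Cl2, 0 °C to rt
Reagents that add atoms: bromine, BrBr
Why: Electrophilic aromatic bromination under swamping-catalyst conditions, in which the AlCl3-complexed acetyl group deactivates C3 of the furan and suppresses side-chain enolisation, so bromine should enter C4 next to the activating methyl group; no stereocenter is formed.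

Step 2
Reactants: 2 1-(4-bromo-5-methylfuran-2-yl)ethan-1-one
Product: 3 (2R)-2-(4-bromo-5-methylfuran-2-yl)pent-4-en-2-ol
Conditions: allylB(pin) (1.2 equiv), CuF2·2H2O (3 mol %), i-Pr-DuPHOS (6 mol %, the enantiomer that gives (R)-3), La(OiPr)3 (4.5 mol %), DMF, −40 °C
Reagents that add atoms: allylboronic acid pinacol ester, C=CCB1OC(C)(C)C(C)(C)O1
Why: Catalytic enantioselective allylboration of a heteroaryl methyl ketone through a chiral allylcopper species, whose ligand distinguishes the flat furyl group from methyl and delivers allyl to the Re face to set C10 as R, while the furyl bromide is inert at this temperature.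

Step 3
Reactants: 3 (2R)-2-(4-bromo-5-methylfuran-2-yl)pent-4-en-2-ol
Product: 5 (2R)-5-acetyl-2-methyl-2-(prop-2-en-1-yl)furan-3(2H)-one, via bromopyranone hemiketal 4 (not isolated)
Conditions: NBS (1.05 equiv), NaHCO3 (1.2 equiv), THF–H2O 4:1, 0 °C; then Et3N (1.5 equiv), 0 °C to rt, one pot
Reagents that add atoms: water, O
Why: Proposed new method: NBS and water oxidise the furan to the (Z)-bromo-ene-1,4-dione (Achmatowicz rearrangement), which the C10 hydroxyl captures at the C4 ketone by 6-exo-trig addition to give the six-membered hemiketal 4; Et3N then reopens the hemiketal, the C10 oxygen adds to C3, which is the beta carbon of the C1 enone and carries bromide, and loss of bromide leaves the five-membered vinylogous ester with C4 expelled as an acetyl group. The closest known reactions are the Perkin coumarin-to-benzofuran ring contraction, in which a ring oxygen likewise moves from a carbonyl carbon to the neighbouring bromoalkene carbon, and the cyclisation of alpha'-hydroxy beta-halo or beta-amino enones to 3(2H)-furanones. The second closure is formally 5-endo-trig, as in the Perkin case, and is driven by irreversible loss of bromide and by the push-pull stabilisation of the product. No stereocenter is created: the C10–O bond is never broken, so C10 stays R, and the hemiketal carbon of 4 becomes planar again. The step needs chemoselectivity for the furan over the terminal alkene, secured by the far higher nucleophilicity of the trisubstituted furan towards one equivalent of NBS at 0 °C, and oxygen closure over the aldol closure of the methyl ketone onto C1 that leads to cyclopentenones, secured by the leaving group on C3 and by the weak amine base.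

Step 4
Reactants: 5 (2R)-5-acetyl-2-methyl-2-(prop-2-en-1-yl)furan-3(2H)-one
Product: 6 1-[(5R)-5-methyl-4-oxo-5-(prop-2-en-1-yl)-4,5-dihydrofuran-2-yl]ethenyl trifluoromethanesulfonate
Conditions: KHMDS (1.05 equiv), THF, −78 °C, inverse addition of 5; then PhNTf2, −78 to 0 °C
Reagents that add atoms: N-phenylbis(trifluoromethanesulfonimide), O=S(=O)(N(c1ccccc1)S(=O)(=O)C(F)(F)F)C(F)(F)F
Why: Standard enol triflate formation, since the acetyl methyl group is the only enolisable position (C10 is quaternary and C2 is vinylic) and inverse addition keeps the enolate away from unreacted electrophilic ketone; no stereocenter is affected.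

Step 5
Reactants: 6 1-[(5R)-5-methyl-4-oxo-5-(prop-2-en-1-yl)-4,5-dihydrofuran-2-yl]ethenyl trifluoromethanesulfonate
Product: 7 1-[(5R)-5-methyl-4-oxo-5-(2-oxoethyl)-4,5-dihydrofuran-2-yl]ethenyl trifluoromethanesulfonate
Conditions: OsO4 (2 mol %), NaIO4 (4 equiv), 2,6-lutidine, dioxane–H2O 3:1, rt
Reagents that add atoms: osmium tetroxide (oxygen carrier), O=[Os](=O)(=O)=O; sodium periodate (terminal oxygen source), [Na+].[O-]I(=O)(=O)=O
Why: Lemieux–Johnson cleavage, in which OsO4 should dihydroxylate the electron-neutral monosubstituted alkene much faster than the electron-poor alkenyl triflate or the push-pull furanone alkene, and periodate cleaves the diol to the C8 aldehyde without touching C10.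

Step 6
Reactants: 8 (4R)-2,2-dimethyl-1,3-dioxolane-4-carbaldehyde; 9 methyl acrylate
Product: 10 methyl 2-{[(4R)-2,2-dimethyl-1,3-dioxolan-4-yl](hydroxy)methyl}prop-2-enoate (both carbinol epimers)
Conditions: DABCO (0.5 equiv), dioxane–H2O 1:1, rt
Reagents that add atoms: none
Why: Morita–Baylis–Hillman reaction of an alpha-alkoxy aldehyde with an acrylate, in which the new carbinol centre (C7) may form as a mixture because it becomes sp2 in the next step, while C6 comes unchanged from the chiral pool.

Step 7
Reactants: 10 methyl 2-{[(4R)-2,2-dimethyl-1,3-dioxolan-4-yl](hydroxy)methyl}prop-2-enoate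
Product: 11 methyl (2Z)-2-(bromomethyl)-3-[(4S)-2,2-dimethyl-1,3-dioxolan-4-yl]prop-2-enoate
Conditions: NBS, Me2S, CH2Cl2, 0 °C to rt
Reagents that add atoms: N-bromosuccinimide, O=C1CCC(=O)N1Br
Why: The bromosulfonium salt from NBS and Me2S activates the allylic alcohol and bromide attacks in SN2' fashion, the standard neutral conversion of Baylis–Hillman adducts into (Z)-2-(bromomethyl)alk-2-enoates, the Z geometry placing the dioxolane trans to the ester.

Step 8
Reactants: 7 1-[(5R)-5-methyl-4-oxo-5-(2-oxoethyl)-4,5-dihydrofuran-2-yl]ethenyl trifluoromethanesulfonate; 11 methyl (2Z)-2-(bromomethyl)-3-[(4S)-2,2-dimethyl-1,3-dioxolan-4-yl]prop-2-enoate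
Product: 12 methyl (3R,4R)-3-[(4S)-2,2-dimethyl-1,3-dioxolan-4-yl]-4-hydroxy-2-methylidene-5-[(2R)-2-methyl-3-oxo-5-(1-{[(trifluoromethyl)sulfonyl]oxy}ethenyl)-2,3-dihydrofuran-2-yl]pentanoate (6S,7R,8R,10R)
Conditions: indium powder (1.5 equiv), THF–H2O 1:1, rt
Reagents that add atoms: none
Why: Indium-mediated Barbier allylation, in which the allylindium from the Z bromide reacts at its gamma carbon C7 through a closed chair that turns the Z geometry into the 7,8-syn adduct, the aldehyde approaches anti to the allylic C6–O bond with C6–H eclipsing the alkene (A(1,3) control, the sense seen for electrophilic additions to Z-allylic dioxolanes) to set C7 as R and hence C8 as R, and the aldehyde reacts far faster than the hindered C1 ketone or the alkenyl triflate.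

Step 9
Reactants: 12 hydroxy ester (6S,7R,8R,10R)
Product: 13 methyl (3R,4R)-3-[(4S)-2,2-dimethyl-1,3-dioxolan-4-yl]-2-methylidene-4-[(3-methylbutanoyl)oxy]-5-[(2R)-2-methyl-3-oxo-5-(1-{[(trifluoromethyl)sulfonyl]oxy}ethenyl)-2,3-dihydrofuran-2-yl]pentanoate
Conditions: isovaleric anhydride, Et3N, DMAP (10 mol %), CH2Cl2, 0 °C
Reagents that add atoms: 3-methylbutanoic anhydride, CC(C)CC(=O)OC(=O)CC(C)C
Why: DMAP-catalysed acylation of the only free hydroxyl group fixes O8 as the isovalerate before it can lactonise onto the acrylate ester and touches no stereocenter.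

Step 10
Reactants: 13 acetonide isovalerate
Product: 14 (1R)-1-[(2S,3R)-2-(hydroxymethyl)-4-methylidene-5-oxooxolan-3-yl]-2-[(2R)-2-methyl-3-oxo-5-(1-{[(trifluoromethyl)sulfonyl]oxy}ethenyl)-2,3-dihydrofuran-2-yl]ethyl 3-methylbutanoate
Conditions: TFA–H2O 9:1, CH2Cl2, 0 °C to rt
Reagents that add atoms: none
Why: Aqueous acid hydrolyses the acetonide and the freed C6 hydroxyl closes onto the methyl ester by 5-exo-trig lactonisation, favoured over the six-membered alternative through O5, to give the 6,7-trans alpha-methylene-gamma-butyrolactone with C6 and C7 unchanged and the primary C5 alcohol free.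

Step 11
Reactants: 14 hydroxymethyl lactone
Product: 15 (1R)-1-[(2S,3R)-2-formyl-4-methylidene-5-oxooxolan-3-yl]-2-[(2R)-2-methyl-3-oxo-5-(1-{[(trifluoromethyl)sulfonyl]oxy}ethenyl)-2,3-dihydrofuran-2-yl]ethyl 3-methylbutanoate
Conditions: Dess–Martin periodinane, CH2Cl2, 0 °C to rt
Reagents that add atoms: none
Why: Dess–Martin oxidation converts the primary alcohol into the aldehyde under neutral conditions that should not epimerise C6 and that tolerate the alkenyl triflate, both esters and the furanone.

Step 12
Reactants: 15 triflate aldehyde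
Product: 16 target (5R,6S,7R,8R,10R)
Conditions: CrCl2 (8 equiv), NiCl2 (0.08 equiv), DMF, rt, slow addition of 15 to a final 2 mM
Reagents that add atoms: none
Why: Intramolecular Nozaki–Hiyama–Kishi reaction, in which zerovalent nickel inserts into the alkenyl triflate, transmetalation gives an alkenylchromium species of trivalent chromium that adds only to the aldehyde, closing the ten-membered ring and forming the 1,1-disubstituted alkene and the allylic alcohol at once, and polar Felkin–Anh attack anti to the C6–O bond should give the 5,6-anti (5R) alcohol.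

Compound list
1 | 1-(5-methylfuran-2-yl)ethan-1-one | CC(=O)c1ccc(C)o1 | starting material
2 | 1-(4-bromo-5-methylfuran-2-yl)ethan-1-one | CC(=O)c1cc(Br)c(C)o1 | intermediate
3 | (2R)-2-(4-bromo-5-methylfuran-2-yl)pent-4-en-2-ol | C=CC[C@@](C)(O)c1cc(Br)c(C)o1 | intermediate
4 | (2R)-5-bromo-6-hydroxy-2,6-dimethyl-2-(prop-2-en-1-yl)-2H-pyran-3(6H)-one (hemiketal epimers) | C=CC[C@@]1(C)OC(C)(O)C(Br)=CC1=O | intermediate
5 | (2R)-5-acetyl-2-methyl-2-(prop-2-en-1-yl)furan-3(2H)-one | C=CC[C@@]1(C)OC(C(C)=O)=CC1=O | intermediate
6 | 1-[(5R)-5-methyl-4-oxo-5-(prop-2-en-1-yl)-4,5-dihydrofuran-2-yl]ethenyl trifluoromethanesulfonate | C=CC[C@@]1(C)OC(C(=C)OS(=O)(=O)C(F)(F)F)=CC1=O | intermediate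
7 | 1-[(5R)-5-methyl-4-oxo-5-(2-oxoethyl)-4,5-dihydrofuran-2-yl]ethenyl trifluoromethanesulfonate | O=CC[C@@]1(C)OC(C(=C)OS(=O)(=O)C(F)(F)F)=CC1=O | intermediate
8 | (4R)-2,2-dimethyl-1,3-dioxolane-4-carbaldehyde | CC1(C)OC[C@H](C=O)O1 | starting material
9 | methyl acrylate | C=CC(=O)OC | starting material
10 | methyl 2-{[(4R)-2,2-dimethyl-1,3-dioxolan-4-yl](hydroxy)methyl}prop-2-enoate (carbinol epimers) | COC(=O)C(=C)C(O)[C@H]1COC(C)(C)O1 | intermediate
11 | methyl (2Z)-2-(bromomethyl)-3-[(4S)-2,2-dimethyl-1,3-dioxolan-4-yl]prop-2-enoate | COC(=O)/C(CBr)=C/[C@H]1COC(C)(C)O1 | intermediate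
12 | Barbier adduct, 8-hydroxy seco ester (6S,7R,8R,10R) | C=C(C(=O)OC)[C@@H]([C@H]1COC(C)(C)O1)[C@H](O)C[C@@]1(C)OC(C(=C)OS(=O)(=O)C(F)(F)F)=CC1=O | intermediate
13 | 8-O-isovaleryl seco ester (6S,7R,8R,10R) | C=C(C(=O)OC)[C@@H]([C@H]1COC(C)(C)O1)[C@H](OC(=O)CC(C)C)C[C@@]1(C)OC(C(=C)OS(=O)(=O)C(F)(F)F)=CC1=O | intermediate
14 | 6,7-trans alpha-methylene lactone with C5 primary alcohol (6S,7R,8R,10R) | C=C1C(=O)O[C@H](CO)[C@H]1[C@H](OC(=O)CC(C)C)C[C@@]1(C)OC(C(=C)OS(=O)(=O)C(F)(F)F)=CC1=O | intermediate
15 | C5 aldehyde of 14 (6S,7R,8R,10R) | C=C1C(=O)O[C@H](C=O)[C@H]1[C@H](OC(=O)CC(C)C)C[C@@]1(C)OC(C(=C)OS(=O)(=O)C(F)(F)F)=CC1=O | intermediate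
16 | CNP0409337.2, 5-hydroxy-8-isovaleryloxy-1-oxo-3,10-epoxygermacra-2,4(15),11(13)-trien-12,6-olide (5R,6S,7R,8R,10R) | C=C1C(=O)O[C@H]2[C@H]1[C@H](OC(=O)CC(C)C)C[C@@]1(C)OC(=CC1=O)C(=C)[C@H]2O | target

Total step count: 12. Longest linear sequence: 10 (steps 1–5 and 8–12).

Steps most likely to fail

Step 3. In the basic aqueous one-pot medium, aldol closure of the methyl ketone onto C1 or hydrolytic breakdown of the bromo-enedione may outrun the shift of the ring oxygen.
The fallback sets out from 3 and returns at 5. It separates the events and makes the C3–O bond under acid.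
- Compound 3 is oxidised with m-CPBA in CH2Cl2 (Achmatowicz rearrangement) and 4 is isolated.
- NaOMe in MeOH at low temperature replaces the bromide by intermolecular addition–elimination on the beta-bromo enone. This gives methoxypyranone hemiketal F1.
- TsOH in benzene opens the hemiketal and closes the alpha'-hydroxy beta-methoxy enone onto C3 with loss of methanol. This is the classical acid-catalysed 3(2H)-furanone closure, and it gives 5.

Step 12. Oligomerisation or protodemetalation of the alkenylchromium species may outrun closure of the strained bridged ring, or the facial selectivity at C5 may be poor.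
The fallback sets out from 14 and returns at 16. It replaces the alkenylmetal addition by a reductive alkyne–aldehyde coupling.
- DBU in CH2Cl2 removes triflic acid from the 1-(triflyloxy)vinyl group of 14 and gives ethynylfuranone alcohol F2.
- Dess–Martin oxidation gives ethynylfuranone aldehyde F3.
- Ni(cod)2 with a bulky N-heterocyclic carbene ligand and Et3SiH under high dilution effects the reductive macrocyclisation. The bulky ligand steers C–C bond formation to the internal alkyne carbon C4 and so gives the exocyclic methylene. The product is macrocyclic triethylsilyl ether F4.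
- HF·pyridine frees the C5 hydroxyl and gives 16.

Step 8. The approach of the aldehyde to the acyclic allylindium may show poor facial selectivity at C7. The Z geometry may also erode, or O8 may lactonise prematurely.
The fallback sets out from 10 and returns at 14. It replaces acyclic A(1,3) control by the face of a ring and the closed chair by an open transition state.
- Aqueous TFA converts 10 into hydroxy lactone diol F5 by loss of the acetonide and lactonisation through O6.
- TBSCl and imidazole silylate the primary hydroxyl and give silyl ether F6.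
- NBS and Me2S displace the allylic hydroxyl in SN2' fashion and give bromomethyl butenolide F7.
- Bu3SnLi with CuBr·SMe2 gives stannylmethyl butenolide F8.
- BF3·OEt2 at −78 °C couples F8 with 7 on the butenolide face opposite the C5 substituent (6,7-trans). The antiperiplanar open transition state is syn-selective for allylstannanes (7,8-syn). The product is alcohol F9.
- Isovaleric anhydride and DMAP give ester F10.
- HF·pyridine removes the silyl group and gives 14.

Further compounds
F1 | step 3 | (2R)-6-hydroxy-5-methoxy-2,6-dimethyl-2-(prop-2-en-1-yl)-2H-pyran-3(6H)-one | C=CC[C@@]1(C)OC(C)(O)C(OC)=CC1=O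
F2 | step 12 | 5-ethynylfuranone analogue of 14 (6S,7R,8R,10R) | C=C1C(=O)O[C@H](CO)[C@H]1[C@H](OC(=O)CC(C)C)C[C@@]1(C)OC(C#C)=CC1=O
F3 | step 12 | 5-ethynylfuranone analogue of 15 (6S,7R,8R,10R) | C=C1C(=O)O[C@H](C=O)[C@H]1[C@H](OC(=O)CC(C)C)C[C@@]1(C)OC(C#C)=CC1=O
F4 | step 12 | 5-O-triethylsilyl ether of 16 | C=C1C(=O)O[C@H]2[C@H]1[C@H](OC(=O)CC(C)C)C[C@@]1(C)OC(=CC1=O)C(=C)[C@H]2O[Si](CC)(CC)CC
F5 | step 8 | (5R)-4-hydroxy-5-(hydroxymethyl)-3-methylideneoxolan-2-one (C4 epimers) | C=C1C(=O)O[C@H](CO)C1O
F6 | step 8 | (5R)-5-{[(tert-butyldimethylsilyl)oxy]methyl}-4-hydroxy-3-methylideneoxolan-2-one (C4 epimers) | C=C1C(=O)O[C@H](CO[Si](C)(C)C(C)(C)C)C1O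
F7 | step 8 | (5S)-3-(bromomethyl)-5-{[(tert-butyldimethylsilyl)oxy]methyl}furan-2(5H)-one | BrCC1=C[C@@H](CO[Si](C)(C)C(C)(C)C)OC1=O
F8 | step 8 | (5S)-5-{[(tert-butyldimethylsilyl)oxy]methyl}-3-[(tributylstannyl)methyl]furan-2(5H)-one | CCCC[Sn](CCCC)(CCCC)CC1=C[C@@H](CO[Si](C)(C)C(C)(C)C)OC1=O
F9 | step 8 | 5-O-TBS, 8-hydroxy analogue of 14 (6S,7R,8R,10R) | C=C1C(=O)O[C@H](CO[Si](C)(C)C(C)(C)C)[C@H]1[C@H](O)C[C@@]1(C)OC(C(=C)OS(=O)(=O)C(F)(F)F)=CC1=O
F10 | step 8 | 5-O-TBS ether of 14 (6S,7R,8R,10R) | C=C1C(=O)O[C@H](CO[Si](C)(C)C(C)(C)C)[C@H]1[C@H](OC(=O)CC(C)C)C[C@@]1(C)OC(C(=C)OS(=O)(=O)C(F)(F)F)=CC1=O
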